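Ring carbon C4 of the furanone is bonded to bromine and to C5 at the same time, so it is traced back to the CBr2 end of an acrylic acid, and the ring is disconnected at C4–C5 and O1–C5. In a single operation, Sonogashira coupling exchanges the bromide cis to the carboxyl group for trimethylsilylethyne and the carboxylate closes onto the new alkyne, giving the 4-bromo-(5Z)-silylmethylidene butenolide; iododesilylation then completes the target. The precursor is 2-[(1R)-1-acetoxybutyl]-3,3-dibromoprop-2-enoic acid, made from a lipase-resolved Baylis–Hillman acetate by ozonolysis, dibromo-olefination and ester cleavage.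

Key step: step 6

Remark on nomenclature: in the open-chain coupling intermediate 12 the alkynyl group is cis to the carboxyl group; because bromine outranks the alkynyl carbon at C3, this geometry carries the descriptor 2E.

Assumption: the lipase is taken to show the usual preference for secondary alcohols and to acylate (R)-3; the configuration and enantiomeric purity of 5 are to be confirmed before it is carried on.

Step 1
Reactants: 1 tert-butyl acrylate; 2 butanal
Product: 3 tert-butyl 3-hydroxy-2-methylidenehexanoate (racemic)
Conditions: DABCO (0.5 equiv), MeOH (1 equiv), neat, rt, 5–10 d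
Reagents that add atoms: none
Why: Morita–Baylis–Hillman reaction: DABCO adds in conjugate fashion to 1, the ammonium enolate attacks the aldehyde and the amine is eliminated, giving the racemic allylic alcohol; no stereocontrol is sought here.

Step 2
Reactants: 3 tert-butyl 3-hydroxy-2-methylidenehexanoate (racemic); 4 vinyl acetate
Product: 5 tert-butyl (3R)-3-(acetyloxy)-2-methylidenehexanoate
Conditions: immobilised Burkholderia cepacia lipase, 4 (3 equiv), tBuOMe, 35 °C, stopped near 40% conversion; chromatography
Reagents that add atoms: none
Why: Lipase-catalysed kinetic resolution by irreversible transesterification: by the empirical size rule for secondary alcohols (large group the ester-bearing vinyl unit, medium group propyl) the (R)-alcohol should be acetylated faster, so the enzyme sets the C3 stereocentre and installs the acetate of the target at once, while the slow (S)-alcohol stays behind and is separated.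

Step 3
Reactants: 5 tert-butyl (3R)-3-(acetyloxy)-2-methylidenehexanoate
Product: 7 tert-butyl (3R)-3-(acetyloxy)-2-oxohexanoate, via secondary ozonide 6 (not isolated)
Conditions: O3, CH2Cl2, −78 °C; then Me2S, −78 °C to rt; used without delay
Reagents that add atoms: ozone, [O-][O+]=O
Why: Ozonolysis with reductive work-up: 1,3-dipolar cycloaddition of ozone to the 1,1-disubstituted alkene, rearrangement to ozonide 6 and reduction by Me2S should give the α-keto ester, the neutral cold conditions leaving both esters and the acetoxy-bearing stereocentre untouched.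

Step 4
Reactants: 7 tert-butyl (3R)-3-(acetyloxy)-2-oxohexanoate; 8 carbon tetrabromide
Product: 9 tert-butyl 2-[(1R)-1-(acetyloxy)butyl]-3,3-dibromoprop-2-enoate
Conditions: 8 (2 equiv), PPh3 (4 equiv), CH2Cl2, 0 °C, 30 min; then 7, 0 °C to rt
Reagents that add atoms: none
Why: Ramirez dibromo-olefination (first stage of the Corey–Fuchs sequence): Ph3P=CBr2 formed in the flask undergoes a Wittig reaction with the ketone, which is activated by the neighbouring ester as in other α-keto esters, and the weakly basic ylide at low temperature should not enolise the acetoxy-bearing centre.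

Step 5
Reactants: 9 tert-butyl 2-[(1R)-1-(acetyloxy)butyl]-3,3-dibromoprop-2-enoate
Product: 10 2-[(1R)-1-(acetyloxy)butyl]-3,3-dibromoprop-2-enoic acid
Conditions: CF3CO2H/CH2Cl2 1:4, 0 °C to rt; co-evaporation with toluene
Reagents that add atoms: none
Why: Acidolysis of a tert-butyl ester through the tert-butyl cation, lost as isobutene; the secondary acetate and the electron-poor dibromoalkene should be inert to anhydrous acid.

Step 6
Reactants: 10 2-[(1R)-1-(acetyloxy)butyl]-3,3-dibromoprop-2-enoic acid; 11 ethynyltrimethylsilane
Product: 13 (1R)-1-{(5Z)-4-bromo-2-oxo-5-[(trimethylsilyl)methylidene]-2,5-dihydrofuran-3-yl}butyl acetate, via bromoenynoic acid 12 (not isolated)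
Conditions: Pd(PPh3)2Cl2 (5 mol%), CuI (10 mol%), Et3N (3 equiv), 11 (1.05 equiv), degassed MeCN, rt
Reagents that add atoms: none
Why: Zerovalent palladium formed in the flask inserts into the C–Br bond of the carboxylate of 10 that lies cis to the carboxylate, the copper acetylide of 11 transmetalates, and reductive elimination forms C4–C5 to give enynoic acid 12 with the alkyne cis to the carboxylate. The carboxylate oxygen then adds anti across the metal-coordinated triple bond and triethylammonium protonates the vinyl–metal bond, closing the furanone ring at O1–C5 in the 5-exo-dig mode and leaving silicon cis to O1, that is the 5Z alkene. The closest known reaction type is the tandem Sonogashira coupling and lactonisation of (Z)-3-haloacrylic acids with terminal alkynes to (Z)-5-ylidenefuran-2(5H)-ones. No stereocentre is formed, and the acetoxy-bearing centre takes no part. The step needs site selection between the two bromides, which the substrate should secure because the carboxylate can precoordinate the metal and is far smaller than the branched 1-acetoxybutyl group beside the other bromide; an acid coupled at the wrong bromide cannot lactonise and would be removed by NaHCO3 extraction. It also needs 5-exo over 6-endo closure, favoured by the bulky silyl terminus that stabilises the carbon–metal bond developing at C6, and mono-coupling, secured by one equivalent of alkyne, a tertiary amine and room temperature so that the C4 bromide of 13 is not engaged.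

Step 7
Reactants: 13 (1R)-1-{(5Z)-4-bromo-2-oxo-5-[(trimethylsilyl)methylidene]-2,5-dihydrofuran-3-yl}butyl acetate
Product: 14 (1R)-1-[(5Z)-4-bromo-5-(iodomethylidene)-2-oxo-2,5-dihydrofuran-3-yl]butyl acetate
Conditions: N-iodosuccinimide (1.2 equiv), (CF3)2CHOH, 0 °C, dark; aq. Na2S2O3 work-up
Reagents that add atoms: N-iodosuccinimide, O=C1CCC(=O)N1I
Why: Iododesilylation of a vinylsilane (electrophilic ipso-substitution): iodonium attacks C6, the cation at C5 is stabilised by the β-silicon and by O1, and loss of silicon along the least-motion path should give the iodide with retention, the 5Z isomer also being the thermodynamically preferred one because iodine stays away from the C4 bromine.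

Compound list
1 | tert-butyl acrylate (tert-butyl prop-2-enoate) | C=CC(=O)OC(C)(C)C | starting material
2 | butanal | CCCC=O | starting material
3 | tert-butyl 3-hydroxy-2-methylidenehexanoate (racemic) | CCCC(O)C(=C)C(=O)OC(C)(C)C | intermediate
4 | vinyl acetate (ethenyl acetate) | CC(=O)OC=C | starting material
5 | tert-butyl (3R)-3-(acetyloxy)-2-methylidenehexanoate | CCC[C@@H](OC(C)=O)C(=C)C(=O)OC(C)(C)C | intermediate
6 | tert-butyl 3-[(1R)-1-(acetyloxy)butyl]-1,2,4-trioxolane-3-carboxylate (secondary ozonide, both epimers at the ring carbon, not isolated) | CCC[C@@H](OC(C)=O)C1(OCOO1)C(=O)OC(C)(C)C | intermediate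
7 | tert-butyl (3R)-3-(acetyloxy)-2-oxohexanoate | CCC[C@@H](OC(C)=O)C(=O)C(=O)OC(C)(C)C | intermediate
8 | carbon tetrabromide | BrC(Br)(Br)Br | starting material
9 | tert-butyl 2-[(1R)-1-(acetyloxy)butyl]-3,3-dibromoprop-2-enoate | CCC[C@@H](OC(C)=O)C(=C(Br)Br)C(=O)OC(C)(C)C | intermediate
10 | 2-[(1R)-1-(acetyloxy)butyl]-3,3-dibromoprop-2-enoic acid | CCC[C@@H](OC(C)=O)C(C(=O)O)=C(Br)Br | intermediate
11 | ethynyltrimethylsilane | C#C[Si](C)(C)C | starting material
12 | (2E)-2-[(1R)-1-(acetyloxy)butyl]-3-bromo-5-(trimethylsilyl)pent-2-en-4-ynoic acid (alkyne cis to carboxyl, not isolated) | CCC[C@@H](OC(C)=O)/C(C(=O)O)=C(Br)/C#C[Si](C)(C)C | intermediate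
13 | (1R)-1-{(5Z)-4-bromo-2-oxo-5-[(trimethylsilyl)methylidene]-2,5-dihydrofuran-3-yl}butyl acetate | CCC[C@@H](OC(C)=O)C1=C(Br)/C(=C/[Si](C)(C)C)OC1=O | intermediate
14 | (1R)-1-[(5Z)-4-bromo-5-(iodomethylidene)-2-oxo-2,5-dihydrofuran-3-yl]butyl acetate | CCC[C@@H](OC(C)=O)C1=C(Br)/C(=C/I)OC1=O | target

Total step count: 7
Longest linear sequence: 7 steps (from 1 and 2 to 14)

Steps most likely to fail

Step 6. What may go wrong is oxidative addition at the bromide beside the acetoxybutyl group, a second coupling at the C4 bromide of the product, or 6-endo closure. The fallback sets out from 9 and comes back at 13, and it differentiates the two halogens before any palladium chemistry. Treatment of 9 with iPrMgCl·LiCl (1.05 equiv, THF, −78 °C) should exchange the bromide cis to the ester, because the resulting magnesium carbenoid is held by chelation to the ester carbonyl (a known ester-directed bromine–magnesium exchange of gem-dibromoalkenes). Quenching with iodine at −78 °C gives tert-butyl (2Z)-2-[(1R)-1-(acetyloxy)butyl]-3-bromo-3-iodoprop-2-enoate F1. CF3CO2H in CH2Cl2 then liberates (2Z)-2-[(1R)-1-(acetyloxy)butyl]-3-bromo-3-iodoprop-2-enoic acid F2. Coupling of F2 with 11 under Pd(PPh3)2Cl2/CuI/Et3N in MeCN at rt should take place at the C–I bond only and lead through 12 to 13.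

Step 2. What may go wrong is insufficient discrimination between the enantiomers of 3, since propyl and the acrylate unit may differ too little in size for the enzyme, so that 5 is carried on with too low enantiomeric purity. The fallback sets out from 2 and comes back at 5, replacing resolution by asymmetric catalysis. SnCl2-catalysed Roskamp homologation of 2 with tert-butyl diazoacetate (CH2Cl2, rt) gives tert-butyl 3-oxohexanoate F3. Noyori hydrogenation (H2, RuCl2[(R)-BINAP], MeOH, 50 °C) gives tert-butyl (3R)-3-hydroxyhexanoate F4. Fráter–Seebach alkylation of its dianion (LiN(iPr)2, 2.2 equiv, THF, −78 to −20 °C) with dimethyl(methylidene)ammonium iodide gives tert-butyl (2R,3R)-2-[(dimethylamino)methyl]-3-hydroxyhexanoate F5, whose C2 centre is destroyed next. Methyl iodide converts it into {(2R,3R)-2-(tert-butoxycarbonyl)-3-hydroxyhexyl}trimethylammonium iodide F6, and DBU eliminates trimethylamine to give tert-butyl (3R)-3-hydroxy-2-methylidenehexanoate F7. Acetylation (Ac2O, pyridine, 4-dimethylaminopyridine) returns to 5.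

Step 7. What may go wrong is sluggish ipso-attack of iodonium on the electron-poor dienyl system, or loss of alkene geometry through a long-lived oxocarbenium ion. The fallback sets out from 13 and comes back at 14, using addition–elimination on an exocyclic methylidene group in place of ipso-substitution. Protodesilylation with CF3CO2H in CH2Cl2 gives (1R)-1-(4-bromo-5-methylidene-2-oxo-2,5-dihydrofuran-3-yl)butyl acetate F8. ICl (CH2Cl2, −78 °C) adds iodine to the methylidene carbon and chloride to C5, giving (1R)-1-[4-bromo-5-chloro-5-(iodomethyl)-2-oxo-2,5-dihydrofuran-3-yl]butyl acetate F9 as a mixture of C5 epimers. Et3N then eliminates hydrogen chloride to give 14; the 5Z isomer is expected because the alternative would press iodine against the C4 bromine, as in the classical halogen addition–dehydrohalogenation route to (Z)-halomethylidene furanones.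

Further compounds
F1 | step 6 | tert-butyl (2Z)-2-[(1R)-1-(acetyloxy)butyl]-3-bromo-3-iodoprop-2-enoate | CCC[C@@H](OC(C)=O)/C(C(=O)OC(C)(C)C)=C(Br)/I
F2 | step 6 | (2Z)-2-[(1R)-1-(acetyloxy)butyl]-3-bromo-3-iodoprop-2-enoic acid | CCC[C@@H](OC(C)=O)/C(C(=O)O)=C(Br)/I
F3 | step 2 | tert-butyl 3-oxohexanoate | CCCC(=O)CC(=O)OC(C)(C)C
F4 | step 2 | tert-butyl (3R)-3-hydroxyhexanoate | CCC[C@@H](O)CC(=O)OC(C)(C)C
F5 | step 2 | tert-butyl (2R,3R)-2-[(dimethylamino)methyl]-3-hydroxyhexanoate | CCC[C@@H](O)[C@@H](CN(C)C)C(=O)OC(C)(C)C
F6 | step 2 | {(2R,3R)-2-(tert-butoxycarbonyl)-3-hydroxyhexyl}trimethylammonium iodide | CCC[C@@H](O)[C@@H](C[N+](C)(C)C)C(=O)OC(C)(C)C.[I-]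
F7 | step 2 | tert-butyl (3R)-3-hydroxy-2-methylidenehexanoate | CCC[C@@H](O)C(=C)C(=O)OC(C)(C)C
F8 | step 7 | (1R)-1-(4-bromo-5-methylidene-2-oxo-2,5-dihydrofuran-3-yl)butyl acetate | CCC[C@@H](OC(C)=O)C1=C(Br)C(=C)OC1=O
F9 | step 7 | (1R)-1-[4-bromo-5-chloro-5-(iodomethyl)-2-oxo-2,5-dihydrofuran-3-yl]butyl acetate | CCC[C@@H](OC(C)=O)C1=C(Br)C(Cl)(CI)OC1=O
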